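**Retrosynthetic overview**
1. Last bond: purine C8 to C2 of ring A, cut back to 8-bromo-2'-deoxyguanosine and a ring A boronate; the sugar, both Boc groups and the MOM ether are removed together in acid.
2. Feature the strategy rests on: in ring A the phenol carbon C1 lies between C2 (bonded to guanine C8) and C6 (bonded to the ether oxygen of ring B), with the benzylic CH2 at C4. This is the pattern of a 3,5-dibromotyrosine ring, whose two equivalent C–Br carbons become one C–O bond and one C–C bond.
3. Second cut: the C6–O diaryl ether bond of the 14-membered meta,para-cyclophane, formed by intramolecular phenol oxidation of a dibromophenol (ring A)/dichlorophenol (ring B) pair; the surviving bromine is the handle for line 1.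
4. Third cut: the cis-(2S,5S)-piperazine, from borane reduction of the diketopiperazine of 3,5-dibromo-L-tyrosine and 3,5-dichloro-L-tyrosine (the latter from L-tyrosine).
5. Ring order: diketopiperazine, piperazine, 14-membered diaryl ether, then attachment of the preformed purine.

Key step: step 8

Assumption (chemistry): 2, 3 and 9 are handled as hydrochlorides and the compound list shows their neutral forms; the guanine NH tautomer is drawn as in the target SMILES.

**Step 1**
Reactants: 1 L-tyrosine
Product: 2 3,5-dichloro-L-tyrosine (collected as hydrochloride)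
Conditions: SO2Cl2 (2.3 equiv), AcOH, rt
Reagents that add atoms: sulfuryl chloride, O=S(=O)(Cl)Cl
Why: Electrophilic aromatic chlorination of the N-protonated amino acid occurs only at the two positions ortho to the activating hydroxyl and leaves the α-stereocentre untouched.

**Step 2**
Reactants: 2 3,5-dichloro-L-tyrosine
Product: 3 3,5-dichloro-L-tyrosine methyl ester (as hydrochloride)
Conditions: SOCl2, MeOH, 0 °C then reflux
Reagents that add atoms: methanol, CO
Why: Fischer esterification driven by HCl generated from SOCl2 in methanol, with the ammonium form protecting the α-centre from racemisation.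

**Step 3**
Reactants: 4 3,5-dibromo-L-tyrosine
Product: 5 N-Boc-3,5-dibromo-L-tyrosine
Conditions: Boc2O (1.1 equiv), NaHCO3, 1,4-dioxane/H2O, rt; KHSO4 to pH 3
Reagents that add atoms: di-tert-butyl dicarbonate, CC(C)(C)OC(=O)OC(=O)OC(C)(C)C
Why: Carbamate formation (Boc protection) at the amine, which is far more nucleophilic than the hindered, acidic 2,6-dibromophenol.

**Step 4**
Reactants: 3 3,5-dichloro-L-tyrosine methyl ester (hydrochloride), 5 N-Boc-3,5-dibromo-L-tyrosine
Product: 6 Boc-(3,5-dibromo-L-Tyr)-(3,5-dichloro-L-Tyr)-OMe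
Conditions: EDC·HCl, HOBt, N-methylmorpholine, DMF, 0 °C to rt
Reagents that add atoms: none
Why: Carbodiimide/HOBt amide coupling of a urethane-protected acid proceeds without racemisation, and the flanked 2,6-dihalophenols are too hindered and too weakly nucleophilic to compete with the amine.

**Step 5**
Reactants: 6 Boc-(3,5-dibromo-L-Tyr)-(3,5-dichloro-L-Tyr)-OMe
Product: 8 (3S,6S)-3-(3,5-dibromo-4-hydroxybenzyl)-6-(3,5-dichloro-4-hydroxybenzyl)piperazine-2,5-dione, via dipeptide amine 7 (not isolated)
Conditions: HCO2H, rt; evaporate; sec-BuOH/toluene (4:1), reflux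
Reagents that add atoms: none
Why: Acidolytic Boc cleavage followed by thermal intramolecular aminolysis of the methyl ester (diketopiperazine formation) closes the six-membered ring under weakly acidic, non-epimerising conditions, so the two L-residues give the cis product.

**Step 6**
Reactants: 8 the diketopiperazine
Product: 9 (2S,5S)-2-(3,5-dibromo-4-hydroxybenzyl)-5-(3,5-dichloro-4-hydroxybenzyl)piperazine (isolated as dihydrochloride)
Conditions: BH3·THF (excess), THF, reflux; then MeOH, 6 M HCl, reflux; evaporate from MeOH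
Reagents that add atoms: none
Why: Borane reduction of both secondary lactams to amines leaves aryl C–Br and C–Cl bonds and the non-enolisable stereocentres alone; excess reagent covers the phenols and acidic methanolysis breaks the amine–borane adducts.

**Step 7**
Reactants: 9 the piperazine (dihydrochloride)
Product: 10 di-tert-butyl (2S,5S)-2-(3,5-dibromo-4-hydroxybenzyl)-5-(3,5-dichloro-4-hydroxybenzyl)piperazine-1,4-dicarboxylate
Conditions: Boc2O (2.5 equiv), Et3N, THF/MeOH, rt; then K2CO3, MeOH, rt
Reagents that add atoms: di-tert-butyl dicarbonate, CC(C)(C)OC(=O)OC(=O)OC(C)(C)C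
Why: N-acylation (Boc protection) of both secondary amines; any aryl tert-butyl carbonate formed on the acidic phenols is removed by the mild methanolysis, which does not touch the carbamates.

**Step 8**
Reactants: 10 the di-Boc bis-phenol
Product: 12 di-Boc bromo-dichloro macrocyclic diaryl ether (ring A phenol flanked by Br and the ether oxygen), via bromodienone 11 (not isolated)
Conditions: Tl(NO3)3·3H2O (2.5 equiv), MeOH (about 1 mM), −25 to 0 °C; aqueous work-up; then Zn, AcOH/THF, rt
Reagents that add atoms: none
Why: Trivalent thallium removes two electrons from the dibromophenol of ring A, and the resulting phenoxonium-type cation is trapped at a bromine-bearing ortho carbon by the hydroxyl oxygen of the ring B dichlorophenol to give the 6-aryloxy-6-bromocyclohexa-2,4-dienone 11 (bromide may be partly exchanged for methoxide, which is harmless); Zn in AcOH then expels the ipso group and restores the ring A phenol with one bromine left. The closest known reaction type is the Tl(NO3)3/Zn diaryl ether synthesis from o,o'-dihalophenol pairs, which is established for tyrosine-derived 14-membered meta,para-cyclophanes of this piperazine type. The 14-membered ring closes by intramolecular ipso O-attack (macro-etherification) onto a carbon that becomes sp3, so the cyclophane strain is taken up only in the strongly driven rearomatisation. The only new stereocentre, the quaternary dienone carbon of 11, is uncontrolled and is erased on reduction, so none is created in 12. The step needs oxidation of ring A rather than ring B and C–O rather than C–C coupling; the lower oxidation potential of the dibromophenol and the halogens on all four ortho carbons secure this, and the equivalence of the two ortho carbons of ring A means only one macrocycle can form. Allylic 1,3-strain from the two carbamates pushes both benzyl arms pseudo-axial, which for the cis isomer means a twist-boat piperazine with both rings on one face, and high dilution suppresses oligomers.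

**Step 9**
Reactants: 12 the bromophenol macrocycle
Product: 13 MOM ether of 12
Conditions: NaH (1.2 equiv), MOMCl (1.3 equiv), THF/DMF, 0 °C to rt
Reagents that add atoms: chloromethyl methyl ether, COCCl
Why: Williamson-type O-alkylation of the only acidic site; the small, highly reactive chloromethyl ether tolerates the flanking bromine and aryloxy group.

**Step 10**
Reactants: 13 the MOM-protected aryl bromide
Product: 14 dichloro macrocyclic aryl pinacol boronate
Conditions: B2pin2 (1.5 equiv), PdCl2(dppf)·CH2Cl2 (5 mol%), KOAc, 1,4-dioxane, 85 °C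
Reagents that add atoms: bis(pinacolato)diboron, CC1(C)OB(OC1(C)C)B1OC(C)(C)C(C)(C)O1
Why: Miyaura borylation; zerovalent palladium inserts into the C–Br bond far faster than into the two hindered C–Cl bonds of ring B, and the weak acetate base prevents biaryl coupling.

**Step 11**
Reactants: 14 the dichloro boronate
Product: 15 chlorine-free MOM-protected macrocyclic aryl pinacol boronate
Conditions: H2 (1 atm), 10% Pd/C, Et3N (4 equiv), MeOH/EtOAc, rt
Reagents that add atoms: none
Why: Palladium-catalysed hydrogenolysis of the aryl C–Cl bonds with triethylamine as HCl acceptor; the pinacol boronate, carbamates, acetal and diaryl ether are inert at room temperature and 1 atm.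

**Step 12**
Reactants: 15 the aryl pinacol boronate, 16 8-bromo-2'-deoxyguanosine
Product: 17 C8-aryl-2'-deoxyguanosine conjugate of the protected macrocycle
Conditions: Pd(OAc)2 (5 mol%), P(C6H4-3-SO3Na)3 (12.5 mol%), Na2CO3, H2O/MeCN (1:2), 80 °C, degassed
Reagents that add atoms: none
Why: Suzuki–Miyaura coupling of the unprotected 8-bromopurine nucleoside with a water-soluble phosphine/palladium catalyst, a combination known to tolerate the free nucleoside and ortho-oxygenated aryl boron partners; the deoxyribose keeps N9 blocked and the purine soluble.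

**Step 13**
Reactants: 17 the protected conjugate
Product: 18 guanipiperazine A (free base after neutralisation)
Conditions: 2 M aq. HCl/1,4-dioxane (1:1), 60 °C; then aq. NH3 to pH 8; reverse-phase chromatography
Reagents that add atoms: none
Why: Acid hydrolysis performs Boc acidolysis, MOM acetal cleavage and depurination in one operation, because the N9–C1' bond of C8-aryl-2'-deoxyguanosines ionises to the deoxyribosyl oxocarbenium ion more readily than in the parent nucleoside; the guanine, the diaryl ether and both piperazine stereocentres are stable to aqueous acid.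

**Compound list**
1 | L-tyrosine | N[C@@H](Cc1ccc(O)cc1)C(=O)O | starting material
2 | 3,5-dichloro-L-tyrosine | N[C@@H](Cc1cc(Cl)c(O)c(Cl)c1)C(=O)O | intermediate
3 | 3,5-dichloro-L-tyrosine methyl ester | N[C@@H](Cc1cc(Cl)c(O)c(Cl)c1)C(=O)OC | intermediate
4 | 3,5-dibromo-L-tyrosine | N[C@@H](Cc1cc(Br)c(O)c(Br)c1)C(=O)O | starting material
5 | N-Boc-3,5-dibromo-L-tyrosine | CC(C)(C)OC(=O)N[C@@H](Cc1cc(Br)c(O)c(Br)c1)C(=O)O | intermediate
6 | Boc-(3,5-dibromo-L-Tyr)-(3,5-dichloro-L-Tyr)-OMe | CC(C)(C)OC(=O)N[C@@H](Cc1cc(Br)c(O)c(Br)c1)C(=O)N[C@@H](Cc1cc(Cl)c(O)c(Cl)c1)C(=O)OC | intermediate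
7 | H-(3,5-dibromo-L-Tyr)-(3,5-dichloro-L-Tyr)-OMe (dipeptide amine, formate salt in the flask) | N[C@@H](Cc1cc(Br)c(O)c(Br)c1)C(=O)N[C@@H](Cc1cc(Cl)c(O)c(Cl)c1)C(=O)OC | intermediate (not isolated)
8 | (3S,6S)-3-(3,5-dibromo-4-hydroxybenzyl)-6-(3,5-dichloro-4-hydroxybenzyl)piperazine-2,5-dione | O=C1N[C@@H](Cc2cc(Cl)c(O)c(Cl)c2)C(=O)N[C@H]1Cc1cc(Br)c(O)c(Br)c1 | intermediate
9 | (2S,5S)-2-(3,5-dibromo-4-hydroxybenzyl)-5-(3,5-dichloro-4-hydroxybenzyl)piperazine | Oc1c(Cl)cc(cc1Cl)C[C@H]1CN[C@H](CN1)Cc1cc(Br)c(O)c(Br)c1 | intermediate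
10 | di-tert-butyl (2S,5S)-2-(3,5-dibromo-4-hydroxybenzyl)-5-(3,5-dichloro-4-hydroxybenzyl)piperazine-1,4-dicarboxylate | Oc1c(Cl)cc(cc1Cl)C[C@H]1CN(C(=O)OC(C)(C)C)[C@H](CN1C(=O)OC(C)(C)C)Cc1cc(Br)c(O)c(Br)c1 | intermediate
11 | macrocyclic 6-aryloxy-2,6-dibromocyclohexa-2,4-dienone (ring A oxidised; either configuration at the sp3 dienone carbon) | BrC1=CC2=CC(Br)(C1=O)Oc1c(Cl)cc(cc1Cl)C[C@H]1CN(C(=O)OC(C)(C)C)[C@H](CN1C(=O)OC(C)(C)C)C2 | intermediate (not isolated)
12 | di-Boc bromo-dichloro macrocyclic diaryl ether (ring A: OH flanked by Br and OAr; ring B: 2,6-dichloro-1,4-phenylene) | Brc1cc2cc(c1O)Oc1c(Cl)cc(cc1Cl)C[C@H]1CN(C(=O)OC(C)(C)C)[C@H](CN1C(=O)OC(C)(C)C)C2 | intermediate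
13 | MOM ether of 12 | COCOc1c(Br)cc2cc1Oc1c(Cl)cc(cc1Cl)C[C@H]1CN(C(=O)OC(C)(C)C)[C@H](CN1C(=O)OC(C)(C)C)C2 | intermediate
14 | dichloro MOM-protected macrocyclic aryl pinacol boronate | COCOc1c(B3OC(C)(C)C(C)(C)O3)cc2cc1Oc1c(Cl)cc(cc1Cl)C[C@H]1CN(C(=O)OC(C)(C)C)[C@H](CN1C(=O)OC(C)(C)C)C2 | intermediate
15 | chlorine-free MOM-protected macrocyclic aryl pinacol boronate | COCOc1c(B3OC(C)(C)C(C)(C)O3)cc2cc1Oc1ccc(cc1)C[C@H]1CN(C(=O)OC(C)(C)C)[C@H](CN1C(=O)OC(C)(C)C)C2 | intermediate
16 | 8-bromo-2'-deoxyguanosine | Nc1nc2c(nc(Br)n2[C@H]2C[C@H](O)[C@@H](CO)O2)c(=O)[nH]1 | starting material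
17 | C8-aryl-2'-deoxyguanosine conjugate of the di-Boc, MOM-protected macrocycle | Nc1nc2c(nc(-c3cc4cc(c3OCOC)Oc3ccc(cc3)C[C@H]3CN(C(=O)OC(C)(C)C)[C@H](CN3C(=O)OC(C)(C)C)C4)n2[C@H]2C[C@H](O)[C@@H](CO)O2)c(=O)[nH]1 | intermediate
18 | guanipiperazine A | Nc1nc2nc(-c3cc4cc(c3O)Oc3ccc(cc3)C[C@H]3CN[C@H](CN3)C4)[nH]c2c(=O)[nH]1 | target

**Totals**
Total step count: 13.
Longest linear sequence: 12 steps (from L-tyrosine 1: steps 1, 2 and 4 to 13).

**Steps most likely to fail**

1. Step 8. The oxidation may be diverted into methanol capture at the para carbon, which only regenerates 10 on zinc reduction, or into intermolecular coupling, or the strained ring may form slowly so that over-oxidation wins. The fallback makes the same C–O bond by copper-mediated substitution; it sets out from compounds 1 and 5 and returns at compound 15.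
 - L-tyrosine 1 is esterified (SOCl2, MeOH) to L-tyrosine methyl ester F1, which is coupled with acid 5 (EDC·HCl, HOBt, DMF) to the dipeptide Boc-(3,5-dibromo-L-Tyr)-L-Tyr-OMe F2.
 - Formic acid and then hot sec-butanol/toluene should give, through the free dipeptide ester H-(3,5-dibromo-L-Tyr)-L-Tyr-OMe F3, the diketopiperazine cyclo(3,5-dibromo-L-Tyr–L-Tyr) F4.
 - BH3·THF reduction gives the (2S,5S)-piperazine bis-phenol F5, and Boc2O gives its di-Boc derivative F6.
 - The much more acidic dibromophenol alone is etherified (K2CO3, 1 equiv; MOMCl; DMF, 0 °C) to the mono-MOM ether F7.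
 - An intramolecular Ullmann coupling (CuI, N,N-dimethylglycine, Cs2CO3, 1,4-dioxane, 100 °C, high dilution) of the ring B phenoxide with one of the two equivalent C–Br bonds of ring A should close the ring to the chlorine-free bromo MOM macrocycle F8.
 - Miyaura borylation as in step 10 then gives boronate 15.

2. Step 12. The lipophilic boronate and the polar nucleoside may not share a phase, the ortho-alkoxy arylboronate may protodeboronate before transmetalation, and the guanine may sequester palladium. The fallback builds the imidazole ring of the purine onto the aryl carbon instead; it sets out from compound 13 and returns at compound 18.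
 - Bromine–lithium exchange on 13 (n-BuLi, THF, −78 °C) and quenching with DMF gives the ring A aldehyde F9.
 - Condensation with 2,5,6-triaminopyrimidin-4(3H)-one (sulfate, NaOAc, DMSO, 90 °C, air) at the 5-amino group and oxidative closure (Traube-type purine synthesis) should give the protected dichloro 8-arylguanine F10.
 - Hydrogenolysis (H2, Pd/C, Et3N, MeOH/DMF) removes the chlorines to give the protected 8-arylguanine F11.
 - The acid treatment of step 13 then gives 18.

3. Step 11. The C–B bond may be lost on the palladium surface, or the hydrogenolysis may stall after one chlorine. The fallback postpones dechlorination until no C–B bond is present; it sets out from compound 14 and returns at compound 17.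
 - Dichloro boronate 14 is coupled with 16 under the conditions of step 12, which should not engage the hindered C–Cl bonds, to give the dichloro C8-aryl-2'-deoxyguanosine conjugate F12.
 - Hydrogenolysis (H2, Pd/C, Et3N, MeOH) then gives 17.

**Further compounds**
F1 | step 8 | L-tyrosine methyl ester | N[C@@H](Cc1ccc(O)cc1)C(=O)OC
F2 | step 8 | Boc-(3,5-dibromo-L-Tyr)-L-Tyr-OMe | CC(C)(C)OC(=O)N[C@@H](Cc1cc(Br)c(O)c(Br)c1)C(=O)N[C@@H](Cc1ccc(O)cc1)C(=O)OC
F3 | step 8 | H-(3,5-dibromo-L-Tyr)-L-Tyr-OMe | N[C@@H](Cc1cc(Br)c(O)c(Br)c1)C(=O)N[C@@H](Cc1ccc(O)cc1)C(=O)OC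
F4 | step 8 | cyclo(3,5-dibromo-L-Tyr–L-Tyr) diketopiperazine | O=C1N[C@@H](Cc2ccc(O)cc2)C(=O)N[C@H]1Cc1cc(Br)c(O)c(Br)c1
F5 | step 8 | (2S,5S)-2-(3,5-dibromo-4-hydroxybenzyl)-5-(4-hydroxybenzyl)piperazine | Oc1ccc(cc1)C[C@H]1CN[C@H](CN1)Cc1cc(Br)c(O)c(Br)c1
F6 | step 8 | di-Boc derivative of F5 | Oc1ccc(cc1)C[C@H]1CN(C(=O)OC(C)(C)C)[C@H](CN1C(=O)OC(C)(C)C)Cc1cc(Br)c(O)c(Br)c1
F7 | step 8 | mono-MOM ether of F6 (MOM on the dibromophenol) | Oc1ccc(cc1)C[C@H]1CN(C(=O)OC(C)(C)C)[C@H](CN1C(=O)OC(C)(C)C)Cc1cc(Br)c(OCOC)c(Br)c1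
F8 | step 8 | chlorine-free bromo MOM macrocycle | COCOc1c(Br)cc2cc1Oc1ccc(cc1)C[C@H]1CN(C(=O)OC(C)(C)C)[C@H](CN1C(=O)OC(C)(C)C)C2
F9 | step 12 | ring A aldehyde of the dichloro MOM macrocycle | COCOc1c(C=O)cc2cc1Oc1c(Cl)cc(cc1Cl)C[C@H]1CN(C(=O)OC(C)(C)C)[C@H](CN1C(=O)OC(C)(C)C)C2
F10 | step 12 | protected dichloro 8-arylguanine | Nc1nc2nc(-c3cc4cc(c3OCOC)Oc3c(Cl)cc(cc3Cl)C[C@H]3CN(C(=O)OC(C)(C)C)[C@H](CN3C(=O)OC(C)(C)C)C4)[nH]c2c(=O)[nH]1
F11 | step 12 | protected 8-arylguanine (chlorine-free) | Nc1nc2nc(-c3cc4cc(c3OCOC)Oc3ccc(cc3)C[C@H]3CN(C(=O)OC(C)(C)C)[C@H](CN3C(=O)OC(C)(C)C)C4)[nH]c2c(=O)[nH]1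
F12 | step 11 | dichloro C8-aryl-2'-deoxyguanosine conjugate | Nc1nc2c(nc(-c3cc4cc(c3OCOC)Oc3c(Cl)cc(cc3Cl)C[C@H]3CN(C(=O)OC(C)(C)C)[C@H](CN3C(=O)OC(C)(C)C)C4)n2[C@H]2C[C@H](O)[C@@H](CO)O2)c(=O)[nH]1
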